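Ring A (the cyclohexene; carotenoid numbering: C1 gem-dimethyl, C3 carbinol, C4=C5 alkene, C6 stereocentre carrying the polyene) is built by a two-carbon ring expansion. Zerovalent-nickel-catalysed insertion of propyne into the acyl–allyl C–C bond of an enantioenriched 2-alkenyl-3,3-dimethylcyclobutanone forms C3–C4 and C5–C6 in one operation and gives the 3-oxo ε-ring. It exploits that C3 is an oxygenated (carbonyl-derived) ring carbon and that C6 is allylic to the C7=C8 alkene, which directs the cleavage and lets the C6 configuration pass on unchanged. Reduction then sets C3, and a C15 phosphonium salt is joined to a C15 polyene aldehyde by Wittig olefination.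

Key step: step 4

Remark on numbering: ring and chain atoms carry carotenoid numbers (ring A C1–C6, chain C7–C15 and C15'–C8') in all intermediates.
Remark on the auxiliary: whichever enantiomer of the trans-2,5-dimethylpyrrolidine amide delivers the (R)-cyclobutanone in step 3 is meant.

Step 1
Reactants: 1 but-3-enoic acid; 2 trans-2,5-dimethylpyrrolidine (enantiomer chosen for the C6 configuration set in step 3)
Product: 3 1-(trans-2,5-dimethylpyrrolidin-1-yl)but-3-en-1-one
Conditions: DCC, HOBt (cat.), CH2Cl2, 0 °C to rt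
Reagents that add atoms: none
Why: Carbodiimide amide coupling under base-free conditions should acylate the C2-symmetric secondary amine while keeping the β,γ-double bond out of conjugation, and no stereocentre is formed.

Step 2
Reactants: 3 1-(trans-2,5-dimethylpyrrolidin-1-yl)but-3-en-1-one; 4 2-methyl-2-vinyl-1,3-dioxolane
Product: 5 (3E)-1-(trans-2,5-dimethylpyrrolidin-1-yl)-4-(2-methyl-1,3-dioxolan-2-yl)but-3-en-1-one
Conditions: second-generation Hoveyda–Grubbs catalyst (5 mol %), 1,4-benzoquinone (10 mol %), 4 in excess, CH2Cl2, 40 °C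
Reagents that add atoms: none
Why: Olefin cross-metathesis between a readily homodimerising terminal alkene and a vinyl group on a fully substituted carbon should favour the cross product as the (E)-alkene for steric reasons, with benzoquinone suppressing hydride-induced migration of the β,γ-alkene.

Step 3
Reactants: 5 (3E)-1-(trans-2,5-dimethylpyrrolidin-1-yl)-4-(2-methyl-1,3-dioxolan-2-yl)but-3-en-1-one; 6 2-methylpropene (isobutylene)
Product: 9 (2R)-3,3-dimethyl-2-[(E)-2-(2-methyl-1,3-dioxolan-2-yl)ethenyl]cyclobutan-1-one, via keteniminium triflate 7 (not isolated), via cyclobutaniminium triflate 8 (not isolated)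
Conditions: Tf2O, 2,4,6-collidine, CH2Cl2, −30 °C; 6 (excess), sealed tube, rt to 40 °C; then aq. NaHCO3, rt
Reagents that add atoms: water, O
Why: In this keteniminium–olefin [2+2] cycloaddition the electrophilic central carbon should take the CH2 terminus of isobutylene and the α-carbon should close onto the tertiary carbon (four-ring closure preferred over closure at the hindered C8), the C2-symmetric pyrrolidine shielding one face to set the α-stereocentre as (R), and buffered hydrolysis should release the ketone and the auxiliary.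

Step 4
Reactants: 9 (2R)-3,3-dimethyl-2-[(E)-2-(2-methyl-1,3-dioxolan-2-yl)ethenyl]cyclobutan-1-one; 10 propyne
Product: 11 (4R)-3,5,5-trimethyl-4-[(E)-2-(2-methyl-1,3-dioxolan-2-yl)ethenyl]cyclohex-2-en-1-one
Conditions: Ni(cod)2 (10 mol %), PCy3 (20 mol %), toluene, 90 °C, sealed vessel, 10 (3 equiv) added slowly
Reagents that add atoms: none
Why: Zerovalent nickel should couple the strained ketone C=O of 9 with propyne by oxidative cyclisation to a spiro oxanickelacyclopentene (C3–C4 bond), β-carbon elimination then cleaves the ring C3–C6 bond to a seven-membered alkenyl(allyl)nickelacycle, and C(sp2)–C(sp3) reductive elimination forms C5–C6 and returns zerovalent nickel. The closest known reaction type is the nickel-catalysed intermolecular insertion of alkynes into the acyl–carbon bond of cyclobutanones (a [4+2] annulation by C–C activation), established with internal alkynes and 3-substituted cyclobutanones, so slow addition is used to keep the terminal alkyne too dilute to oligomerise. Ring A closes by two-carbon ring expansion of the four-membered ring, that is by reductive elimination from the seven-membered nickelacycle and not by an exo or endo attack. No new stereocentre arises: C6 is carried over from 9 with retention, since nickel takes the place of the departing carbonyl carbon and hands the alkenyl carbon to the same face, and the (E)-alkene should survive as the syn-allyl. The step needs cleavage on the alkenyl-bearing side and not the CH2 side (secured by allyl stabilisation of the forming C–Ni bond), the unsubstituted terminus of propyne on the carbonyl carbon (secured by the H versus CH3 steric difference at the congested spiro carbon), and closure at C6 instead of the far allyl terminus C8 (secured by the fully substituted ketal carbon on C8 and by six- over eight-membered ring formation).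

Step 5
Reactants: 11 (4R)-3,5,5-trimethyl-4-[(E)-2-(2-methyl-1,3-dioxolan-2-yl)ethenyl]cyclohex-2-en-1-one
Product: 12 (1S,4R)-3,5,5-trimethyl-4-[(E)-2-(2-methyl-1,3-dioxolan-2-yl)ethenyl]cyclohex-2-en-1-ol
Conditions: (R)-2-methyl-CBS-oxazaborolidine (20 mol %), catecholborane, toluene, −78 °C; MeOH, then aq. NaOH work-up
Reagents that add atoms: none
Why: In this Corey–Bakshi–Shibata reduction the oxazaborolidine should bind the carbonyl lone pair on the CH2 side (the alkene flank acting as the large group) and deliver hydride in the 1,2-mode to one face, so the (R)-catalyst is expected to set C3 as (S), cis to the side chain, under reagent control.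

Step 6
Reactants: 12 (1S,4R)-3,5,5-trimethyl-4-[(E)-2-(2-methyl-1,3-dioxolan-2-yl)ethenyl]cyclohex-2-en-1-ol
Product: 13 (3E)-4-[(1R,4S)-4-hydroxy-2,6,6-trimethylcyclohex-2-en-1-yl]but-3-en-2-one
Conditions: PPTS (cat.), acetone/H2O (4:1), rt
Reagents that add atoms: water, O
Why: Acid-catalysed hydrolysis of the allylic dioxolane by a pyridinium acid should be fast at an acidity that does not ionise the ring allylic alcohol, so the methyl ketone is released with both stereocentres untouched.

Step 7
Reactants: 13 (3E)-4-[(1R,4S)-4-hydroxy-2,6,6-trimethylcyclohex-2-en-1-yl]but-3-en-2-one; 14 vinylmagnesium bromide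
Product: 15 (1E)-1-[(1R,4S)-4-hydroxy-2,6,6-trimethylcyclohex-2-en-1-yl]-3-methylpenta-1,4-dien-3-ol (both C9 epimers)
Conditions: 14 (3 equiv), THF, −20 to 0 °C; aqueous work-up
Reagents that add atoms: none
Why: Grignard 1,2-addition to the methyl enone should follow deprotonation of the hydroxyl group by the first equivalent, and the uncontrolled tertiary carbinol centre is of no consequence because step 8 destroys it.

Step 8
Reactants: 15 (1E)-1-[(1R,4S)-4-hydroxy-2,6,6-trimethylcyclohex-2-en-1-yl]-3-methylpenta-1,4-dien-3-ol; 16 triphenylphosphine hydrobromide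
Product: 17 [(2E,4E)-5-[(1R,4S)-4-hydroxy-2,6,6-trimethylcyclohex-2-en-1-yl]-3-methylpenta-2,4-dien-1-yl]triphenylphosphonium bromide
Conditions: 16 (1.05 equiv), MeOH, 0 °C to rt; crystallisation
Reagents that add atoms: none
Why: In this allylic transposition–phosphonium salt formation the tertiary bis-allylic carbinol should ionise to a pentadienyl cation that triphenylphosphine traps at the primary terminus, mainly as the (2E,4E) salt, while the weakly acidic reagent is not expected to ionise the secondary ring allylic alcohol.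

Step 9
Reactants: 18 1,1-dimethoxypropan-2-one; 14 vinylmagnesium bromide
Product: 19 1,1-dimethoxy-2-methylbut-3-en-2-ol (racemic)
Conditions: 14 (1.1 equiv), THF, −78 to 0 °C; aqueous work-up
Reagents that add atoms: none
Why: Grignard addition to the ketone of the acetal-protected ketoaldehyde should give the tertiary vinyl carbinol, whose stereocentre disappears in step 10.

Step 10
Reactants: 19 1,1-dimethoxy-2-methylbut-3-en-2-ol; 16 triphenylphosphine hydrobromide
Product: 20 [(2E)-4,4-dimethoxy-3-methylbut-2-en-1-yl]triphenylphosphonium bromide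
Conditions: 16 (1.0 equiv), MeOH, rt
Reagents that add atoms: none
Why: The same allylic transposition as in step 8 should give the primary allylic phosphonium salt with the trisubstituted alkene mainly (E), the dimethyl acetal being degenerate towards methanol.

Step 11
Reactants: 20 [(2E)-4,4-dimethoxy-3-methylbut-2-en-1-yl]triphenylphosphonium bromide; 21 (2E,4E,6E)-2,7-dimethylocta-2,4,6-trienedial
Product: 22 (2E,4E,6E,8E,10E)-12,12-dimethoxy-2,7,11-trimethyldodeca-2,4,6,8,10-pentaenal
Conditions: NaOMe, MeOH/CH2Cl2, 0 °C, 21 (3 equiv); then I2 (cat.), CH2Cl2, daylight, rt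
Reagents that add atoms: none
Why: Wittig olefination of the allylic ylide with an excess of the symmetrical dialdehyde should give the mono-adduct, and iodine-catalysed equilibration should bring the new disubstituted alkene to the (E) form.

Step 12
Reactants: 17 [(2E,4E)-5-[(1R,4S)-4-hydroxy-2,6,6-trimethylcyclohex-2-en-1-yl]-3-methylpenta-2,4-dien-1-yl]triphenylphosphonium bromide; 22 (2E,4E,6E,8E,10E)-12,12-dimethoxy-2,7,11-trimethyldodeca-2,4,6,8,10-pentaenal
Product: 24 (2E,4E,6E,8E,10E,12E,14E,16E)-17-[(1R,4S)-4-hydroxy-2,6,6-trimethylcyclohex-2-en-1-yl]-2,6,11,15-tetramethylheptadeca-2,4,6,8,10,12,14,16-octaenal, via C30 dimethyl acetal 23 (not isolated)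
Conditions: NaOMe, MeOH/CH2Cl2, 0 °C to rt; then PPTS (cat.), acetone/H2O, 0 °C to rt; heptane, 80 °C (Z to E equilibration)
Reagents that add atoms: water, O
Why: Wittig olefination should form the C11=C12 bond, the hindered (11Z) isomer should equilibrate thermally to the all-(E) polyene, and the polyenal dimethyl acetal, which hydrolyses through a highly stabilised oxocarbenium ion, should be cleaved by a pyridinium acid without affecting the two stereocentres.

Compound list
1 | but-3-enoic acid | C=CCC(=O)O | starting material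
2 | trans-2,5-dimethylpyrrolidine (one enantiomer; hand of the amine not drawn here or in 3, 5, 7 and 8) | CC1CCC(C)N1 | starting material
3 | 1-(trans-2,5-dimethylpyrrolidin-1-yl)but-3-en-1-one | C=CCC(=O)N1C(C)CCC1C | intermediate
4 | 2-methyl-2-vinyl-1,3-dioxolane | C=CC1(C)OCCO1 | starting material
5 | (3E)-1-(trans-2,5-dimethylpyrrolidin-1-yl)-4-(2-methyl-1,3-dioxolan-2-yl)but-3-en-1-one | CC1CCC(C)N1C(=O)C/C=C/C1(C)OCCO1 | intermediate
6 | 2-methylpropene (isobutylene) | CC(C)=C | starting material
7 | trans-2,5-dimethyl-1-[(3E)-4-(2-methyl-1,3-dioxolan-2-yl)buta-1,3-dien-1-ylidene]pyrrolidinium triflate (keteniminium triflate) | CC1CCC(C)[N+]1=C=C/C=C/C1(C)OCCO1.[O-]S(=O)(=O)C(F)(F)F | intermediate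
8 | 1-{(2R)-3,3-dimethyl-2-[(E)-2-(2-methyl-1,3-dioxolan-2-yl)ethenyl]cyclobutylidene}-trans-2,5-dimethylpyrrolidinium triflate (cyclobutaniminium triflate) | CC1CCC(C)[N+]1=C1CC(C)(C)[C@H]1/C=C/C1(C)OCCO1.[O-]S(=O)(=O)C(F)(F)F | intermediate
9 | (2R)-3,3-dimethyl-2-[(E)-2-(2-methyl-1,3-dioxolan-2-yl)ethenyl]cyclobutan-1-one | O=C1CC(C)(C)[C@H]1/C=C/C1(C)OCCO1 | intermediate
10 | propyne | CC#C | starting material
11 | (4R)-3,5,5-trimethyl-4-[(E)-2-(2-methyl-1,3-dioxolan-2-yl)ethenyl]cyclohex-2-en-1-one | CC1=CC(=O)CC(C)(C)[C@H]1/C=C/C1(C)OCCO1 | intermediate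
12 | (1S,4R)-3,5,5-trimethyl-4-[(E)-2-(2-methyl-1,3-dioxolan-2-yl)ethenyl]cyclohex-2-en-1-ol | CC1=C[C@@H](O)CC(C)(C)[C@H]1/C=C/C1(C)OCCO1 | intermediate
13 | (3E)-4-[(1R,4S)-4-hydroxy-2,6,6-trimethylcyclohex-2-en-1-yl]but-3-en-2-one | CC1=C[C@@H](O)CC(C)(C)[C@H]1/C=C/C(C)=O | intermediate
14 | vinylmagnesium bromide | C=C[Mg]Br | starting material
15 | (1E)-1-[(1R,4S)-4-hydroxy-2,6,6-trimethylcyclohex-2-en-1-yl]-3-methylpenta-1,4-dien-3-ol (both C9 epimers) | CC1=C[C@@H](O)CC(C)(C)[C@H]1/C=C/C(C)(O)C=C | intermediate
16 | triphenylphosphine hydrobromide | [Br-].c1ccc(cc1)[PH+](c1ccccc1)c1ccccc1 | starting material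
17 | [(2E,4E)-5-[(1R,4S)-4-hydroxy-2,6,6-trimethylcyclohex-2-en-1-yl]-3-methylpenta-2,4-dien-1-yl]triphenylphosphonium bromide | CC1=C[C@@H](O)CC(C)(C)[C@H]1/C=C/C(C)=C/C[P+](c1ccccc1)(c1ccccc1)c1ccccc1.[Br-] | intermediate
18 | 1,1-dimethoxypropan-2-one | COC(OC)C(C)=O | starting material
19 | 1,1-dimethoxy-2-methylbut-3-en-2-ol (racemic) | COC(OC)C(C)(O)C=C | intermediate
20 | [(2E)-4,4-dimethoxy-3-methylbut-2-en-1-yl]triphenylphosphonium bromide | COC(OC)/C(C)=C/C[P+](c1ccccc1)(c1ccccc1)c1ccccc1.[Br-] | intermediate
21 | (2E,4E,6E)-2,7-dimethylocta-2,4,6-trienedial | O=C/C(C)=C/C=C/C=C(\C)C=O | starting material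
22 | (2E,4E,6E,8E,10E)-12,12-dimethoxy-2,7,11-trimethyldodeca-2,4,6,8,10-pentaenal | O=C/C(C)=C/C=C/C=C(C)/C=C/C=C(\C)C(OC)OC | intermediate
23 | (1S,4R)-4-[(1E,3E,5E,7E,9E,11E,13E,15E)-17,17-dimethoxy-3,7,12,16-tetramethylheptadeca-1,3,5,7,9,11,13,15-octaen-1-yl]-3,5,5-trimethylcyclohex-2-en-1-ol | CC1=C[C@@H](O)CC(C)(C)[C@H]1/C=C/C(C)=C/C=C/C(C)=C/C=C/C=C(C)/C=C/C=C(\C)C(OC)OC | intermediate
24 | (2E,4E,6E,8E,10E,12E,14E,16E)-17-[(1R,4S)-4-hydroxy-2,6,6-trimethylcyclohex-2-en-1-yl]-2,6,11,15-tetramethylheptadeca-2,4,6,8,10,12,14,16-octaenal, i.e. (3S,6R)-3-hydroxy-8'-apo-ε-caroten-8'-al | CC1=C[C@@H](O)CC(C)(C)[C@H]1/C=C/C(C)=C/C=C/C(C)=C/C=C/C=C(C)/C=C/C=C(\C)C=O | target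

Total step count: 12. Longest linear sequence: 9 steps (steps 1 to 8, then step 12).

Steps most likely to fail

Step 4. What may go wrong: oligomerisation of the terminal alkyne outrunning the hetero-coupling, C–C cleavage on the CH2 side of the ketone, acyl–allyl side reactions (1,3-acyl shift, decarbonylation), or allyl isomerisation eroding the C6 configuration and the (E)-alkene. The fallback sets out from 9 and comes back at 11, building the same oxametallacyclopentene stoichiometrically instead of by oxidative cyclisation. Addition of 1-propynyllithium (from 10 and n-BuLi, THF, −78 °C) to 9 should give the tertiary propargylic alcohol (2R)-3,3-dimethyl-2-[(E)-2-(2-methyl-1,3-dioxolan-2-yl)ethenyl]-1-(prop-1-yn-1-yl)cyclobutan-1-ol F1. Hydroxyl-directed trans-hydroalumination with NaAlH2(OCH2CH2OMe)2 followed by iodinolysis should give (2R)-1-[(Z)-2-iodoprop-1-en-1-yl]-3,3-dimethyl-2-[(E)-2-(2-methyl-1,3-dioxolan-2-yl)ethenyl]cyclobutan-1-ol F2, with iodine cis to the carbinol carbon. Pd(OAc)2/PPh3 with Cs2CO3 in toluene at 80 °C should then effect oxidative addition, palladium alkoxide formation, β-carbon elimination of the allylic ring bond and reductive elimination (the palladium-catalysed ring-opening coupling of tert-cyclobutanols, here intramolecular) to give enone 11. The alkyne regiochemistry is then fixed by synthesis and no free terminal alkyne meets the catalyst.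

Step 3. What may go wrong: poor facial selectivity of the cycloaddition, or epimerisation of the α-alkenyl iminium ion or ketone through its dienamine or dienol; closure at C8 and loss of the ketal under the activating conditions are lesser concerns. The fallback sets out from 5 and comes back at 12, and no longer relies on the auxiliary for the C6 configuration. The scalemic cyclobutanone, that is 9 together with its enantiomer (2S)-3,3-dimethyl-2-[(E)-2-(2-methyl-1,3-dioxolan-2-yl)ethenyl]cyclobutan-1-one F3, is carried through step 4 to 11 and its enantiomer (4S)-3,5,5-trimethyl-4-[(E)-2-(2-methyl-1,3-dioxolan-2-yl)ethenyl]cyclohex-2-en-1-one F4. The reagent-controlled reduction of step 5 then turns the two C6 enantiomers into diastereomers, the cis alcohol 12 and the trans alcohol (1S,4S)-3,5,5-trimethyl-4-[(E)-2-(2-methyl-1,3-dioxolan-2-yl)ethenyl]cyclohex-2-en-1-ol F5, which are separated by chromatography. This is a resolution through a catalyst-controlled reduction in place of auxiliary induction.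

Step 5. What may go wrong: facial selectivity governed by the substrate instead of the catalyst, the axial methyl group on C1 and the side chain steering hydride towards the trans alcohol. The fallback sets out from 11 and comes back at 12. Reduction without a chiral catalyst (NaBH4, CeCl3·7H2O, MeOH, −40 °C, Luche conditions) is followed by separation of the trans alcohol (1R,4R)-3,5,5-trimethyl-4-[(E)-2-(2-methyl-1,3-dioxolan-2-yl)ethenyl]cyclohex-2-en-1-ol F6. Mitsunobu inversion (4-nitrobenzoic acid, PPh3, DIAD, THF, 0 °C) should give (1S,4R)-3,5,5-trimethyl-4-[(E)-2-(2-methyl-1,3-dioxolan-2-yl)ethenyl]cyclohex-2-en-1-yl 4-nitrobenzoate F7, and methanolysis (K2CO3, MeOH) should give 12.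

Further compounds
F1 | step 4 | (2R)-3,3-dimethyl-2-[(E)-2-(2-methyl-1,3-dioxolan-2-yl)ethenyl]-1-(prop-1-yn-1-yl)cyclobutan-1-ol (both C1 epimers) | CC#CC1(O)CC(C)(C)[C@H]1/C=C/C1(C)OCCO1
F2 | step 4 | (2R)-1-[(Z)-2-iodoprop-1-en-1-yl]-3,3-dimethyl-2-[(E)-2-(2-methyl-1,3-dioxolan-2-yl)ethenyl]cyclobutan-1-ol (both C1 epimers) | C/C(I)=C/C1(O)CC(C)(C)[C@H]1/C=C/C1(C)OCCO1
F3 | step 3 | (2S)-3,3-dimethyl-2-[(E)-2-(2-methyl-1,3-dioxolan-2-yl)ethenyl]cyclobutan-1-one | O=C1CC(C)(C)[C@@H]1/C=C/C1(C)OCCO1
F4 | step 3 | (4S)-3,5,5-trimethyl-4-[(E)-2-(2-methyl-1,3-dioxolan-2-yl)ethenyl]cyclohex-2-en-1-one | CC1=CC(=O)CC(C)(C)[C@@H]1/C=C/C1(C)OCCO1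
F5 | step 3 | (1S,4S)-3,5,5-trimethyl-4-[(E)-2-(2-methyl-1,3-dioxolan-2-yl)ethenyl]cyclohex-2-en-1-ol | CC1=C[C@@H](O)CC(C)(C)[C@@H]1/C=C/C1(C)OCCO1
F6 | step 5 | (1R,4R)-3,5,5-trimethyl-4-[(E)-2-(2-methyl-1,3-dioxolan-2-yl)ethenyl]cyclohex-2-en-1-ol | CC1=C[C@H](O)CC(C)(C)[C@H]1/C=C/C1(C)OCCO1
F7 | step 5 | (1S,4R)-3,5,5-trimethyl-4-[(E)-2-(2-methyl-1,3-dioxolan-2-yl)ethenyl]cyclohex-2-en-1-yl 4-nitrobenzoate | CC1=C[C@@H](OC(=O)c2ccc(cc2)[N+](=O)[O-])CC(C)(C)[C@H]1/C=C/C1(C)OCCO1
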